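**Retrosynthetic overview**
1. Target 13 ⇐ isoxazoline acetate 12: the β-hydroxy ketone (acyl C=O plus the free allylic OH) is stored as a 2-isoxazoline and released last by N–O cleavage, so the two allylic oxygens are never both free.
2. 12 ⇐ enone 10: convex-face 1,2-reduction of the ring ketone, then acetylation of the only secondary OH.
3. 10 ⇐ cycloadduct 6: Rubottom hydroxylation of the ring-fusion carbon, then β-elimination of the silyloxy group to create the ring alkene.
4. 6 ⇐ tridecanenitrile oxide (from tridecanal oxime 2) + (S)-4-silyloxycyclopentenone 3: a 1,3-dipolar cycloaddition anti to OTBS makes the C–C(acyl) and C–O bonds.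
5. Rings: the cyclopentene ring is bought with 3; the isoxazoline is the only ring formed (step 2) and it is opened again in step 7.

Assumption: tridecanal and (4S)-4-[(tert-butyldimethylsilyl)oxy]cyclopent-2-en-1-one are bought; the latter is the only source of chirality. The route is designed on paper and has not been run.

**Step 1**
Reactants: 1 tridecanal
Product: 2 tridecanal oxime
Conditions: NH2OH·HCl, NaOAc, EtOH/H2O, rt
Reagents that add atoms: hydroxylamine hydrochloride, NO.Cl
Why: Oxime condensation of an unhindered aldehyde; no stereocentre is involved and both E and Z oximes give the same nitrile oxide.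

**Step 2**
Reactants: 2 tridecanal oxime (1.5 equiv); 3 (4S)-4-[(tert-butyldimethylsilyl)oxy]cyclopent-2-en-1-one
Product: 6 (3aR,6S,6aS)-6-[(tert-butyldimethylsilyl)oxy]-3-dodecyl-3a,5,6,6a-tetrahydro-4H-cyclopenta[d]isoxazol-4-one, via N-hydroxytridecanimidoyl chloride 4 (not isolated), via tridecanenitrile oxide 5 (not isolated)
Conditions: NCS, DMF, rt; then 3, NaHCO3 (solid), EtOAc, rt
Reagents that add atoms: none
Why: Huisgen nitrile oxide–alkene 1,3-dipolar cycloaddition; the concerted suprafacial addition gives the cis-fused isoxazoline, the dipole adds anti to the bought C4–OTBS group (setting C3a and C6a), and enone polarisation plus the bulk of the silyl ether should put the oxygen terminus on the β-carbon so that the future acyl carbon bonds to C-α.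

**Step 3**
Reactants: 6 (3aR,6S,6aS)-6-[(tert-butyldimethylsilyl)oxy]-3-dodecyl-3a,5,6,6a-tetrahydro-4H-cyclopenta[d]isoxazol-4-one
Product: 9 (3aS,6S,6aR)-6-[(tert-butyldimethylsilyl)oxy]-3-dodecyl-3a-hydroxy-3a,5,6,6a-tetrahydro-4H-cyclopenta[d]isoxazol-4-one, via trimethylsilyl enol ether 7 (not isolated), via trimethylsilyloxy ketone 8 (not isolated)
Conditions: TMSOTf, Et3N, CH2Cl2, 0 °C; pentane, filter; then mCPBA, CH2Cl2, −20 °C; then citric acid, MeOH, rt
Reagents that add atoms: mCPBA, OOC(=O)c1cccc(Cl)c1
Why: Rubottom oxidation: soft enolisation takes the doubly activated C3a–H (α to C=O and C=N), and because only the cis-fused bicycle is accessible the oxygen must enter on the face of the former H, trans to the ring C–O bond, which fixes the tertiary carbinol before any enone exists whose planar dienolate could erase C3a/C6a.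

**Step 4**
Reactants: 9 (3aS,6S,6aR)-6-[(tert-butyldimethylsilyl)oxy]-3-dodecyl-3a-hydroxy-3a,5,6,6a-tetrahydro-4H-cyclopenta[d]isoxazol-4-one
Product: 10 (3aS,6aR)-3-dodecyl-3a-hydroxy-3a,6a-dihydro-4H-cyclopenta[d]isoxazol-4-one
Conditions: DBU (1.1 equiv), CH2Cl2, 0 °C, short reaction time
Reagents that add atoms: none
Why: E1cB β-elimination of silanolate through the only remaining enolisable position (C5) gives the conjugated enone and so the ring alkene of the target; the quaternary C3a and the fused C6a are untouched, and the bought stereocentre is given up only after it has relayed its information.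

**Step 5**
Reactants: 10 (3aS,6aR)-3-dodecyl-3a-hydroxy-3a,6a-dihydro-4H-cyclopenta[d]isoxazol-4-one
Product: 11 (3aR,4S,6aR)-3-dodecyl-4,6a-dihydro-3aH-cyclopenta[d]isoxazole-3a,4-diol
Conditions: NaBH4, CeCl3·7H2O, MeOH, −78 °C
Reagents that add atoms: none
Why: Luche 1,2-reduction: hydride should attack the convex face of the cis-fused bicycle (the face of the angular OH, anti to the isoxazoline ring), so the new carbinol is trans to the tertiary OH and cis to the future acyl group, while the C=N–O unit is not reduced.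

**Step 6**
Reactants: 11 (3aR,4S,6aR)-3-dodecyl-4,6a-dihydro-3aH-cyclopenta[d]isoxazole-3a,4-diol
Product: 12 (3aR,4S,6aR)-3-dodecyl-3a-hydroxy-4,6a-dihydro-3aH-cyclopenta[d]isoxazol-4-yl acetate
Conditions: Ac2O, pyridine, 0 °C → rt
Reagents that add atoms: acetic anhydride, CC(=O)OC(C)=O
Why: Acylation of the only secondary alcohol (the hindered tertiary α-hydroxyl does not react without DMAP); placing the acetate now keeps the two allylic oxygens distinguishable when the second one is released.

**Step 7**
Reactants: 12 (3aR,4S,6aR)-3-dodecyl-3a-hydroxy-4,6a-dihydro-3aH-cyclopenta[d]isoxazol-4-yl acetate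
Product: 13 (1S,4R,5S)-4,5-dihydroxy-5-tridecanoylcyclopent-2-en-1-yl acetate
Conditions: Mo(CO)6, MeCN/H2O (15:1), 80 °C
Reagents that add atoms: water, O
Why: Mo(CO)6-mediated reductive N–O cleavage of the 2-isoxazoline gives the β-hydroxy ketimine, which hydrolyses in situ to the β-hydroxy ketone; no stereocentre is touched, the α-carbon is quaternary so dehydration is impossible, and the ring alkene is not reduced.

**Compound list**
1 | tridecanal | CCCCCCCCCCCCC=O | starting material
2 | tridecanal oxime (E/Z mixture) | CCCCCCCCCCCCC=NO | intermediate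
3 | (4S)-4-[(tert-butyldimethylsilyl)oxy]cyclopent-2-en-1-one | O=C1C=C[C@@H](O[Si](C)(C)C(C)(C)C)C1 | starting material
4 | N-hydroxytridecanimidoyl chloride | CCCCCCCCCCCCC(Cl)=NO | intermediate
5 | tridecanenitrile oxide | CCCCCCCCCCCCC#[N+][O-] | intermediate
6 | (3aR,6S,6aS)-6-[(tert-butyldimethylsilyl)oxy]-3-dodecyl-3a,5,6,6a-tetrahydro-4H-cyclopenta[d]isoxazol-4-one | CCCCCCCCCCCCC1=NO[C@@H]2[C@@H](O[Si](C)(C)C(C)(C)C)CC(=O)[C@H]12 | intermediate
7 | (6S,6aS)-6-[(tert-butyldimethylsilyl)oxy]-3-dodecyl-4-[(trimethylsilyl)oxy]-6,6a-dihydro-5H-cyclopenta[d]isoxazole | CCCCCCCCCCCCC1=NO[C@@H]2[C@@H](O[Si](C)(C)C(C)(C)C)CC(O[Si](C)(C)C)=C12 | intermediate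
8 | (3aS,6S,6aR)-6-[(tert-butyldimethylsilyl)oxy]-3-dodecyl-3a-[(trimethylsilyl)oxy]-3a,5,6,6a-tetrahydro-4H-cyclopenta[d]isoxazol-4-one | CCCCCCCCCCCCC1=NO[C@@H]2[C@@H](O[Si](C)(C)C(C)(C)C)CC(=O)[C@]12O[Si](C)(C)C | intermediate
9 | (3aS,6S,6aR)-6-[(tert-butyldimethylsilyl)oxy]-3-dodecyl-3a-hydroxy-3a,5,6,6a-tetrahydro-4H-cyclopenta[d]isoxazol-4-one | CCCCCCCCCCCCC1=NO[C@@H]2[C@@H](O[Si](C)(C)C(C)(C)C)CC(=O)[C@]12O | intermediate
10 | (3aS,6aR)-3-dodecyl-3a-hydroxy-3a,6a-dihydro-4H-cyclopenta[d]isoxazol-4-one | CCCCCCCCCCCCC1=NO[C@@H]2C=CC(=O)[C@]12O | intermediate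
11 | (3aR,4S,6aR)-3-dodecyl-4,6a-dihydro-3aH-cyclopenta[d]isoxazole-3a,4-diol | CCCCCCCCCCCCC1=NO[C@@H]2C=C[C@H](O)[C@]12O | intermediate
12 | (3aR,4S,6aR)-3-dodecyl-3a-hydroxy-4,6a-dihydro-3aH-cyclopenta[d]isoxazol-4-yl acetate | CCCCCCCCCCCCC1=NO[C@@H]2C=C[C@H](OC(C)=O)[C@]12O | intermediate
13 | (1S,4R,5S)-4,5-dihydroxy-5-tridecanoylcyclopent-2-en-1-yl acetate (CNP0284288.2) | CCCCCCCCCCCCC(=O)[C@]1(O)[C@H](O)C=C[C@@H]1OC(C)=O | target

**Step count and risks**
Total step count: 7. Longest linear sequence: 7 steps (1 → 2 → 6 → 9 → 10 → 11 → 12 → 13); 6 steps from the chiral enone 3.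

Three steps most likely to fail:

Step 2 (cycloaddition). The aliphatic nitrile oxide can dimerise to the furoxan faster than it adds to a moderately reactive enone, and some of the 6-oxo regioisomer is expected. The fallback changes the dipole and sets out from 2 and 3. Oxime 2 is oxidised (CF3CO3H, NaHCO3, MeCN) to 1-nitrotridecane F1, which TMSCl/Et3N converts into trimethylsilyl tridecane-1-nitronate F2. This dipole cannot dimerise and can be warmed with 3 (40–60 °C) to give the N-silyloxy isoxazolidine cycloadduct F3, again anti to OTBS and cis-fused. Catalytic TsOH in CH2Cl2 then eliminates trimethylsilanol, and the sequence comes back to the route at 6.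

Step 4 (elimination). Enone 10 is base-labile: its vinylogous C6a–H can be removed, which may trigger N–O fragmentation, and the α-ketol may rearrange under DBU. The fallback replaces the direct E1cB loss of silanolate by deprotection and activation, and sets out from 9. HF·pyridine in MeCN removes the silyl group to give the dihydroxy ketone F4. MsCl/Et3N at −30 °C converts the secondary alcohol into the mesylate F5, which loses methanesulfonate under these much milder conditions and comes back to the route at 10.

Step 7 (unmasking). Hot Mo(0) may ionise the allylic acetate or promote acetyl migration between the cis-1,3 oxygens (which would erode the ee), and the β-hydroxy ketone may undergo retro-aldol cleavage. The fallback separates reduction from hydrolysis and sets out from 12. SmI2 (THF, −78 → 0 °C) cleaves the N–O bond by single-electron transfer and stops at the β-hydroxy ketimine F6. After the excess reductant is quenched with air, the imine is hydrolysed on wet silica gel or with aqueous oxalic acid at 0 °C, which comes back to the route at 13.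

**Further compounds**
F1 | step 2 | 1-nitrotridecane | CCCCCCCCCCCCC[N+](=O)[O-]
F2 | step 2 | trimethylsilyl tridecane-1-nitronate | CCCCCCCCCCCCC=[N+]([O-])O[Si](C)(C)C
F3 | step 2 | (3aR,6S,6aS)-6-[(tert-butyldimethylsilyl)oxy]-3-dodecyl-2-[(trimethylsilyl)oxy]hexahydro-4H-cyclopenta[d]isoxazol-4-one (C3/N epimers) | CCCCCCCCCCCCC1N(O[Si](C)(C)C)O[C@@H]2[C@@H](O[Si](C)(C)C(C)(C)C)CC(=O)[C@H]12
F4 | step 4 | (3aS,6S,6aR)-3-dodecyl-3a,6-dihydroxy-3a,5,6,6a-tetrahydro-4H-cyclopenta[d]isoxazol-4-one | CCCCCCCCCCCCC1=NO[C@@H]2[C@@H](O)CC(=O)[C@]12O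
F5 | step 4 | (3aS,6S,6aR)-3-dodecyl-3a-hydroxy-4-oxo-3a,5,6,6a-tetrahydro-4H-cyclopenta[d]isoxazol-6-yl methanesulfonate | CCCCCCCCCCCCC1=NO[C@@H]2[C@@H](OS(C)(=O)=O)CC(=O)[C@]12O
F6 | step 7 | (1S,4R,5S)-4,5-dihydroxy-5-(1-iminotridecyl)cyclopent-2-en-1-yl acetate | CCCCCCCCCCCCC(=N)[C@]1(O)[C@H](O)C=C[C@@H]1OC(C)=O
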